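**Retrosynthetic overview**
1. The target is the malonic half ester of allylic alcohol 20 (Meldrum's acid). 20 is cut at C9–C8 of the side chain into ring sulfone 13 and the geranyl-derived C10 bromide 16 (sulfone alkylation, then reductive loss of sulfur).
2. The only ring is closed at the C6–C1 bond (ring numbering: C1 = stereogenic CH, C2 = C(CH3)2, C6 = carbon bearing the exocyclic CH2) by a rhodium-catalysed enantioselective 6-exo conjugate alkenylation of the acyclic, achiral boryl vinyl sulfone 12. This one step makes the ring, the only stereocentre and the exocyclic methylene, and leaves the sulfone on C9 as the handle for the side chain.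
3. Enabling feature: C6 is the substituted carbon of a 1,1-disubstituted exocyclic alkene bonded directly to the tertiary C1, whose other ring neighbour C2 is quaternary and whose third substituent is the C9 methylene. Hence C6 can be an α-borylvinyl nucleophile, C1 the β-carbon of a vinyl sulfone activated from C9, and C2 a gem-dimethyl tether carbon without γ-hydrogens (no isomerisation of the acceptor, Thorpe–Ingold compression).
4. 12 comes in five steps from isobutyronitrile, 5-iodopent-1-yne and 2-(methylsulfonyl)pyridine.

Key step: step 6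

Remark: the sense of induction of chiraphos in step 6 is not asserted here; the ligand antipode that delivers C6 to the Re face of the β-carbon is to be used (both antipodes are commercial).

**Step 1**
Reactants: 1 isobutyronitrile; 2 5-iodopent-1-yne
Product: 4 2,2-dimethylhept-6-ynenitrile, via lithiated isobutyronitrile 3 (not isolated)
Conditions: LiN(i-Pr)2 (1.05 equiv), THF, −78 °C; then 2, −78 °C to rt
Reagents that add atoms: none
Why: SN2 alkylation of a nitrile-stabilised tertiary carbanion by a primary iodide should outrun proton transfer from the terminal alkyne at low temperature and cannot over-alkylate, because the product has no α-hydrogen.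

**Step 2**
Reactants: 4 2,2-dimethylhept-6-ynenitrile
Product: 6 6-bromo-2,2-dimethylhept-6-enenitrile, via bromoalkenylborane 5 (not isolated)
Conditions: B-bromo-9-BBN (1.2 equiv), CH2Cl2, 0 °C to rt; then AcOH, rt
Reagents that add atoms: B-bromo-9-borabicyclo[3.3.1]nonane BrB1C2CCCC1CCC2
Why: syn-bromoboration of a terminal alkyne (haloboration) puts boron on the terminal and bromine on the internal carbon, and protodeboronation with acetic acid should leave the 2-bromo-1-alkene.

**Step 3**
Reactants: 6 6-bromo-2,2-dimethylhept-6-enenitrile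
Product: 7 2,2-dimethyl-6-(4,4,5,5-tetramethyl-1,3,2-dioxaborolan-2-yl)hept-6-enenitrile
Conditions: B2pin2 (1.1 equiv), PdCl2(PPh3)2 (3 mol %), PPh3 (6 mol %), KOPh (1.5 equiv), toluene, 50 °C
Reagents that add atoms: bis(pinacolato)diboron CC1(C)OB(OC1(C)C)B1OC(C)(C)C(C)(C)O1
Why: Miyaura borylation of a 1-alkenyl bromide (oxidative addition to zerovalent palladium, phenoxide-assisted transmetallation, reductive elimination) should give the alkenyl boronate with the nitrile untouched, and is placed before the acceptor alkene exists so that no Heck cyclisation can compete.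

**Step 4**
Reactants: 7 2,2-dimethyl-6-(4,4,5,5-tetramethyl-1,3,2-dioxaborolan-2-yl)hept-6-enenitrile
Product: 9 2,2-dimethyl-6-(4,4,5,5-tetramethyl-1,3,2-dioxaborolan-2-yl)hept-6-enal, via N-aluminoaldimine 8 (not isolated)
Conditions: i-Bu2AlH (1.2 equiv), toluene, −78 °C; then aqueous potassium sodium tartrate, 0 °C to rt
Reagents that add atoms: water O
Why: partial hydride reduction of the nitrile stops at the N-aluminated aldimine, which should hydrolyse to the aldehyde on work-up; the quaternary α-carbon excludes enolisation and the pinacol boronate tolerates the hydride at −78 °C.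

**Step 5**
Reactants: 9 2,2-dimethyl-6-(4,4,5,5-tetramethyl-1,3,2-dioxaborolan-2-yl)hept-6-enal; 10 2-(methylsulfonyl)pyridine
Product: 12 2-{[(1E)-3,3-dimethyl-7-(4,4,5,5-tetramethyl-1,3,2-dioxaborolan-2-yl)octa-1,7-dien-1-yl]sulfonyl}pyridine, via lithiated phosphonate 11 (not isolated)
Conditions: 10, LiN(SiMe3)2 (2.1 equiv), ClP(O)(OEt)2 (1.05 equiv), THF, −78 °C; then 9, −78 °C to rt
Reagents that add atoms: none
Why: Horner–Wadsworth–Emmons olefination with the sulfonyl-stabilised phosphonate carbanion made in the flask should convert the hindered, non-enolisable aldehyde into the (E)-vinyl sulfone, the E geometry following from the reversible addition and the bulk of the tertiary alkyl group.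

**Step 6**
Reactants: 12 2-{[(1E)-3,3-dimethyl-7-(4,4,5,5-tetramethyl-1,3,2-dioxaborolan-2-yl)octa-1,7-dien-1-yl]sulfonyl}pyridine
Product: 13 2-({[(1S)-2,2-dimethyl-6-methylidenecyclohexyl]methyl}sulfonyl)pyridine
Conditions: Rh(acac)(C2H4)2 (5 mol %), chiraphos (2,3-bis(diphenylphosphino)butane, antipode for Re-face attack, 6 mol %), K3PO4 (0.5 equiv), dioxane/H2O 10:1, 0.05 M, 90 °C
Reagents that add atoms: none
Why: Proposed new method: the alkenyl boronate is expected to transmetallate to a monovalent rhodium hydroxide carrying the chiral bisphosphine, the alkenylrhodium at the future C6 then inserts the tethered vinyl sulfone (held on rhodium by N,O-chelation of the 2-pyridylsulfonyl group) so that C6 bonds to the β-carbon (future C1), and water protonates the α-sulfonyl alkylrhodium at C9 and returns the rhodium hydroxide. The closest known reaction types are the intermolecular rhodium/chiraphos-catalysed enantioselective conjugate addition of alkenylboronic acids to β-substituted vinyl 2-pyridyl sulfones (Hayashi–Miyaura type) and the ring-closing 1,4-addition of alkenylrhodium intermediates to tethered acceptors in rhodium-catalysed arylative enyne cyclisations; untested is the ring-closing use with a 1,1-disubstituted alkenyl boronate and a β-tert-alkyl acceptor. The cyclohexane ring closes in the 6-exo-trig mode at C6–C1, and because boron is replaced ipso the exocyclic methylene is delivered in place without any chance of migration into the ring. The C1 stereocentre is under catalyst control: the bisphosphine differentiates the two faces of the chelated (E)-vinyl sulfone, and bonding of C6 to the Re face of the β-carbon gives (S). The step needs ring closure to outrun protodeboronation and β-hydride elimination; the gem-dimethyl carbon C2 compresses the tether (Thorpe–Ingold effect) and leaves no γ-hydrogen for isomerisation of the acceptor, high dilution suppresses intermolecular addition, and the chelated α-sulfonyl rhodium should be protonated and not eliminated in aqueous dioxane.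

**Step 7**
Reactants: 14 geranyl acetate
Product: 15 (2E,6E)-8-hydroxy-3,7-dimethylocta-2,6-dien-1-yl acetate
Conditions: SeO2 (0.1 equiv), t-BuOOH (3 equiv), salicylic acid (0.1 equiv), CH2Cl2, rt
Reagents that add atoms: tert-butyl hydroperoxide CC(C)(C)OO (terminal oxygen source; SeO2 O=[Se]=O is the catalytic oxygen carrier)
Why: Riley allylic oxidation (ene reaction then [2,3]-sigmatropic shift) should oxidise the (E)-methyl group of the electron-richer distal alkene, the allylic acetate deactivating the proximal one.

**Step 8**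
Reactants: 15 (2E,6E)-8-hydroxy-3,7-dimethylocta-2,6-dien-1-yl acetate
Product: 16 (2E,6E)-8-bromo-3,7-dimethylocta-2,6-dien-1-yl acetate
Conditions: CBr4 (1.2 equiv), PPh3 (1.25 equiv), CH2Cl2, 0 °C
Reagents that add atoms: carbon tetrabromide BrC(Br)(Br)Br
Why: the Appel reaction should replace the primary allylic hydroxyl by bromide through SN2 on the alkoxyphosphonium ion, without allylic transposition, loss of E geometry or attack on the acetate.

**Step 9**
Reactants: 13 2-({[(1S)-2,2-dimethyl-6-methylidenecyclohexyl]methyl}sulfonyl)pyridine; 16 (2E,6E)-8-bromo-3,7-dimethylocta-2,6-dien-1-yl acetate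
Product: 18 (2E,6E)-9-[(1S)-2,2-dimethyl-6-methylidenecyclohexyl]-3,7-dimethyl-9-(pyridin-2-ylsulfonyl)nona-2,6-dien-1-yl acetate (both C9 epimers), via lithiated sulfone 17 (not isolated)
Conditions: LiN(SiMe3)2 (1.05 equiv), THF/DMPU, −78 °C; then 16, −78 to −30 °C
Reagents that add atoms: none
Why: alkylation of the α-sulfonyl carbanion by the allylic bromide (SN2) should be much faster than attack on the acetate at low temperature; the C1 stereocentre is not acidic and stays untouched, and the new C9 centre is irrelevant because sulfur is removed next.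

**Step 10**
Reactants: 18 (2E,6E)-9-[(1S)-2,2-dimethyl-6-methylidenecyclohexyl]-3,7-dimethyl-9-(pyridin-2-ylsulfonyl)nona-2,6-dien-1-yl acetate
Product: 20 (2E,6E)-9-[(1S)-2,2-dimethyl-6-methylidenecyclohexyl]-3,7-dimethylnona-2,6-dien-1-ol, via desulfonylated acetate 19 (not isolated)
Conditions: Mg turnings (10 equiv), MeOH, 0 °C to rt; then K2CO3 (0.5 equiv), same flask, rt
Reagents that add atoms: none
Why: reductive desulfonylation by electron transfer from magnesium to the electron-poor 2-pyridyl sulfone should cleave the C9–S bond and protonate C9, so that both C9 epimers converge on one methylene; the isolated alkenes are not reduced, and methoxide then removes the acetate by transesterification.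

**Step 11**
Reactants: 20 (2E,6E)-9-[(1S)-2,2-dimethyl-6-methylidenecyclohexyl]-3,7-dimethylnona-2,6-dien-1-ol
Product: 21 3-{[(2E,6E)-9-[(1S)-2,2-dimethyl-6-methylidenecyclohexyl]-3,7-dimethylnona-2,6-dien-1-yl]oxy}-3-oxopropanoic acid
Conditions: Meldrum's acid (1.1 equiv), toluene, 90 °C
Reagents that add atoms: Meldrum's acid (2,2-dimethyl-1,3-dioxane-4,6-dione) CC1(C)OC(=O)CC(=O)O1
Why: alcoholysis of Meldrum's acid by the primary allylic alcohol opens the acylal with loss of acetone and should give the malonic acid monoester directly, below the temperature of decarboxylation and without protecting the free acid.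

**Compound list**
1 | isobutyronitrile | CC(C)C#N | starting material
2 | 5-iodopent-1-yne | C#CCCCI | starting material
3 | lithiated isobutyronitrile | [Li+].C[C-](C)C#N | intermediate (not isolated)
4 | 2,2-dimethylhept-6-ynenitrile | C#CCCCC(C)(C)C#N | intermediate
5 | 9-[(1Z)-2-bromo-6-cyano-6-methylhept-1-en-1-yl]-9-borabicyclo[3.3.1]nonane | N#CC(C)(C)CCC/C(Br)=C/B1C2CCCC1CCC2 | intermediate (not isolated)
6 | 6-bromo-2,2-dimethylhept-6-enenitrile | C=C(Br)CCCC(C)(C)C#N | intermediate
7 | 2,2-dimethyl-6-(4,4,5,5-tetramethyl-1,3,2-dioxaborolan-2-yl)hept-6-enenitrile | C=C(B1OC(C)(C)C(C)(C)O1)CCCC(C)(C)C#N | intermediate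
8 | N-(diisobutylalumanyl)aldimine of 9 | C=C(B1OC(C)(C)C(C)(C)O1)CCCC(C)(C)C=N[Al](CC(C)C)CC(C)C | intermediate (not isolated)
9 | 2,2-dimethyl-6-(4,4,5,5-tetramethyl-1,3,2-dioxaborolan-2-yl)hept-6-enal | C=C(B1OC(C)(C)C(C)(C)O1)CCCC(C)(C)C=O | intermediate
10 | 2-(methylsulfonyl)pyridine | CS(=O)(=O)c1ccccn1 | starting material
11 | lithium salt of diethyl [(pyridin-2-ylsulfonyl)methyl]phosphonate | [Li+].CCOP(=O)(OCC)[CH-]S(=O)(=O)c1ccccn1 | intermediate (not isolated)
12 | 2-{[(1E)-3,3-dimethyl-7-(4,4,5,5-tetramethyl-1,3,2-dioxaborolan-2-yl)octa-1,7-dien-1-yl]sulfonyl}pyridine | C=C(B1OC(C)(C)C(C)(C)O1)CCCC(C)(C)/C=C/S(=O)(=O)c1ccccn1 | intermediate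
13 | 2-({[(1S)-2,2-dimethyl-6-methylidenecyclohexyl]methyl}sulfonyl)pyridine | C=C1CCCC(C)(C)[C@@H]1CS(=O)(=O)c1ccccn1 | intermediate
14 | geranyl acetate, (2E)-3,7-dimethylocta-2,6-dien-1-yl acetate | CC(C)=CCC/C(C)=C/COC(C)=O | starting material
15 | (2E,6E)-8-hydroxy-3,7-dimethylocta-2,6-dien-1-yl acetate | CC(=O)OC/C=C(C)/CC/C=C(C)/CO | intermediate
16 | (2E,6E)-8-bromo-3,7-dimethylocta-2,6-dien-1-yl acetate | CC(=O)OC/C=C(C)/CC/C=C(C)/CBr | intermediate
17 | lithiated sulfone 13 (carbanion at C9) | [Li+].C=C1CCCC(C)(C)[C@@H]1[CH-]S(=O)(=O)c1ccccn1 | intermediate (not isolated)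
18 | (2E,6E)-9-[(1S)-2,2-dimethyl-6-methylidenecyclohexyl]-3,7-dimethyl-9-(pyridin-2-ylsulfonyl)nona-2,6-dien-1-yl acetate, both C9 epimers | C=C1CCCC(C)(C)[C@@H]1C(S(=O)(=O)c1ccccn1)C/C(C)=C/CC/C(C)=C/COC(C)=O | intermediate
19 | (2E,6E)-9-[(1S)-2,2-dimethyl-6-methylidenecyclohexyl]-3,7-dimethylnona-2,6-dien-1-yl acetate | C=C1CCCC(C)(C)[C@@H]1CC/C(C)=C/CC/C(C)=C/COC(C)=O | intermediate (not isolated)
20 | (2E,6E)-9-[(1S)-2,2-dimethyl-6-methylidenecyclohexyl]-3,7-dimethylnona-2,6-dien-1-ol | C=C1CCCC(C)(C)[C@@H]1CC/C(C)=C/CC/C(C)=C/CO | intermediate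
21 | 3-{[(2E,6E)-9-[(1S)-2,2-dimethyl-6-methylidenecyclohexyl]-3,7-dimethylnona-2,6-dien-1-yl]oxy}-3-oxopropanoic acid | C=C1CCCC(C)(C)[C@@H]1CC/C(C)=C/CC/C(C)=C/COC(=O)CC(=O)O | target

**Step count and risk**
Total: 11 steps. Longest linear sequence: 9 steps (steps 1–6, then 9–11); steps 7 and 8 form the side branch.

Step 6 (labelled step, highest risk). The process at risk is loss of the carbon–boron bond by protodeboronation, or protonation of the alkenylrhodium, before the hindered β-carbon is reached; weak facial discrimination is the second risk. The fallback gives up catalyst control, closes the same bond by known radical chemistry and resolves afterwards. It sets out from bromide 6 and comes back at 13. Reduction of 6 with i-Bu2AlH passes through the N-aluminoaldimine F1 and gives 6-bromo-2,2-dimethylhept-6-enal F2. Olefination of F2 with 11 as in step 5 gives 2-{[(1E)-7-bromo-3,3-dimethylocta-1,7-dien-1-yl]sulfonyl}pyridine F3. Tin hydride treatment (Bu3SnH, AIBN, benzene, 80 °C, slow addition) should generate the alkenyl radical, which adds 6-exo-trig to the sulfone-activated alkene and gives the racemic sulfone F4. Separation of the enantiomers of F4 by preparative chromatography on a chiral stationary phase delivers 13.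

Step 9. The process at risk is proton or acyl transfer between the allylic acetate and the carbanion, competing with a slow SN2 at the congested C9. The fallback changes the protecting-group strategy to a silyl ether. It sets out from 13 and comes back at 20. Commercial geraniol is silylated (t-BuMe2SiCl, imidazole) to tert-butyl{[(2E)-3,7-dimethylocta-2,6-dien-1-yl]oxy}dimethylsilane F5, oxidised (SeO2, t-BuOOH) to (2E,6E)-8-[(tert-butyldimethylsilyl)oxy]-2,6-dimethylocta-2,6-dien-1-ol F6 and brominated (CBr4, PPh3) to the silyl ether bromide F7. Carbanion 17 is alkylated with F7 to the silyl ether sulfone F8, Mg in MeOH removes sulfur to give the silyl ether F9, and Bu4NF frees 20.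

Step 2. The process at risk is complexation of the bromoborane by the nitrile, with slow addition and unselective hydrobromination by adventitious HBr. The fallback reaches the alkenyl boronate through an enol triflate. It sets out from alkyne 4 and comes back at 7. Markovnikov hydration of 4 ((Ph3P)AuNTf2 catalyst, aqueous MeOH) gives 2,2-dimethyl-6-oxoheptanenitrile F10. Kinetic deprotonation on the methyl side (LiN(i-Pr)2, THF, −78 °C; the nitrile has no α-hydrogen) gives the lithium enolate F11, which PhNTf2 traps as 6-cyano-6-methylhept-1-en-2-yl trifluoromethanesulfonate F12. Miyaura borylation of F12 under the conditions of step 3 gives 7.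

**Further compounds**
F1 | step 6 | N-(diisobutylalumanyl)aldimine of 6-bromo-2,2-dimethylhept-6-enal | C=C(Br)CCCC(C)(C)C=N[Al](CC(C)C)CC(C)C
F2 | step 6 | 6-bromo-2,2-dimethylhept-6-enal | C=C(Br)CCCC(C)(C)C=O
F3 | step 6 | 2-{[(1E)-7-bromo-3,3-dimethylocta-1,7-dien-1-yl]sulfonyl}pyridine | C=C(Br)CCCC(C)(C)/C=C/S(=O)(=O)c1ccccn1
F4 | step 6 | racemic 2-{[(2,2-dimethyl-6-methylidenecyclohexyl)methyl]sulfonyl}pyridine | C=C1CCCC(C)(C)C1CS(=O)(=O)c1ccccn1
F5 | step 9 | tert-butyl{[(2E)-3,7-dimethylocta-2,6-dien-1-yl]oxy}dimethylsilane | CC(C)=CCC/C(C)=C/CO[Si](C)(C)C(C)(C)C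
F6 | step 9 | (2E,6E)-8-[(tert-butyldimethylsilyl)oxy]-2,6-dimethylocta-2,6-dien-1-ol | OC/C(C)=C/CC/C(C)=C/CO[Si](C)(C)C(C)(C)C
F7 | step 9 | {[(2E,6E)-8-bromo-3,7-dimethylocta-2,6-dien-1-yl]oxy}(tert-butyl)dimethylsilane | BrC/C(C)=C/CC/C(C)=C/CO[Si](C)(C)C(C)(C)C
F8 | step 9 | 2-({(3E,7E)-9-[(tert-butyldimethylsilyl)oxy]-1-[(1S)-2,2-dimethyl-6-methylidenecyclohexyl]-3,7-dimethylnona-3,7-dien-1-yl}sulfonyl)pyridine, both epimers | C=C1CCCC(C)(C)[C@@H]1C(S(=O)(=O)c1ccccn1)C/C(C)=C/CC/C(C)=C/CO[Si](C)(C)C(C)(C)C
F9 | step 9 | tert-butyl{[(2E,6E)-9-[(1S)-2,2-dimethyl-6-methylidenecyclohexyl]-3,7-dimethylnona-2,6-dien-1-yl]oxy}dimethylsilane | C=C1CCCC(C)(C)[C@@H]1CC/C(C)=C/CC/C(C)=C/CO[Si](C)(C)C(C)(C)C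
F10 | step 2 | 2,2-dimethyl-6-oxoheptanenitrile | CC(=O)CCCC(C)(C)C#N
F11 | step 2 | lithium 6-cyano-6-methylhept-1-en-2-olate | [Li+].C=C([O-])CCCC(C)(C)C#N
F12 | step 2 | 6-cyano-6-methylhept-1-en-2-yl trifluoromethanesulfonate | C=C(OS(=O)(=O)C(F)(F)F)CCCC(C)(C)C#N
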